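Throughout, germacrane numbering is used: ring carbons C1–C10, lactone carbons C11–C13 on C7, methyls C14 (on C10) and C15 (on C4). β is the face of the ring that carries C11. Oxygens are named after their carbon (O8 on C8, and so on).

## The problem

1. The target is a cyclodecane with a C1 ketone, a C3 carbinol, a ring-cis trisubstituted C4=C5 alkene, an α-methylene-γ-lactone fused trans across C6 (oxygen) and C7 (carbon), a tiglate on O8, a secondary carbinol at C9 and a methyl carbinol at C10. No bridging bond helps; the ten-membered ring itself must be made, and made with the alkene cis.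
2. It has six stereocentres, (3S,6R,7S,8S,9S,10S). C11, O8, O9 and O10 sit contiguously on the β face, O6 on the α face, and O3 (β) is isolated beyond the alkene.
3. C8 and C9 form a cis-diol that a chiral-pool arene cis-dihydrodiol can supply. They can then govern C7, which is adjacent and epimerisable while C6 is a ketone. They can also govern C10, provided O9 is tied to the oxygen on C1.
4. C6 has to be set against its neighbour C7. C3 has no neighbour to lean on and is best set in a rigid precursor.
5. The α-methylene lactone (Michael acceptor), the tiglate (acyl shift to a free neighbouring hydroxyl, attack by amide bases), the C1/C3 β-hydroxy ketone and the C1/C10 ketol will not survive rough treatment. The methylene group, the ester and the free hydroxyls therefore have to appear late, and O8 must be told apart from O9 and O10.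
6. The enabling feature is that C4=C5 and the C1 ketone/C10 carbinol pair (an oxidised C1=C10 enol ether) are the two alkenes of a 1,5-diene, C5=C4–C3–C2–C1=C10, whose ends are spanned by C6–C9. That is what a bicyclo[2.2.0]hexane (C1, C2, C3, C4, C5, C10) fused to a cyclohexanone (C5–C10) releases on cycloreversion.
7. O9 and the C1 oxygen are 1,3-related across C10, so a single silicon atom can tie them together.

## Retrosynthesis

**33 back to 29.** The last bonds cut are the Si–O bonds at O3, O9 and O10 and the O8–acyl bond (33 ⇒ 32 ⇒ 30 ⇒ 29). The tiglate comes late because it would not survive the amide base used for the methylene group and would migrate between free hydroxyls. O8 is kept as a 4-methoxybenzyl ether because its oxidative removal is orthogonal to silicon. Compound 29 already holds every ring carbon and all six stereocentres. The forward steps only need acylation of the single free hydroxyl and fluoride cleavage.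

**29 back to 27.** The C10–O10 bond is cut and the C1 ketone is returned to a C1=C10 enol ether whose oxygen is joined to O9 through a di-tert-butylsilylene. Hydroxylating a C1 ketone enolate instead would need regiocontrol (C2 against C10) and face control on a flexible ring. The cyclic enol ether fixes the regiochemistry, holds O9 in the alkene plane so that only the face of H9 is open, and ends as a 9,10-silylene that leaves O8 as the only oxygen to unmask. The forward step is a Rubottom oxidation.

**27 back to 22.** C11=C13 is cut to the saturated lactone 24, and the lactone C12–O6 bond and the C6–H bond are cut to the enone ester 22. Methylenation is placed before C1 becomes a ketone because the C2 hydrogens of a C1 ketone would be more acidic than the lactone α-hydrogens. The forward reduction must deliver hydride to the face of C6 that carries the C7 side chain.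

**22 back to 21 (key cut).** Reconnecting C1 to C4 and C5 to C10 folds the ten-membered dienone into a cyclobutane fused to a cyclobutane and to a cyclohexanone. Against ring closure by C–C bond formation or fragmentation of a decalin, this cut makes both alkenes and the medium ring in one unimolecular, strain-driven step and delivers the C1 oxygen already as an enol ether. The precursor 21 is a compact tricycle in which C3 and C7 can be set with conformational control. The forward step must open along C5–C10, keep C4=C5 cis, and stop before a Cope rearrangement.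

**21 back to 13 and 14.** At C3 the O–Si and C–H bonds are cut back to the ketone 19 and its dimethyl ketal 18. A ketal keeps the four-carbon partner achiral until the tricycle can dictate the face. At C7 the C7–C11 bond is cut to methyl glyoxylate 14 and ketone 13 (via 17). Aldol condensation followed by hydrogenation is chosen over direct alkylation because the enolate carries a β-alkoxy group and must be trapped at −78 °C.

**13 back to 5 and 10.** The two Si–O bonds are cut (13 ⇒ 12 ⇒ 11), then C1–C10 and C4–C5, which is an enone–alkene photocycloaddition between cyclohexenone 5 and siloxycyclobutene 10. The forward step must join head to tail (oxygen-bearing C1 to the β-carbon C10), on the face away from O8 and O9, with the four-membered ring pointing away from the six-membered ring. Only that isomer can accept the silylene.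

**Partners.** Cyclobutene 10 comes from cyclobutanone 9, the [2+2] adduct of methylketene 8 (from propanoyl chloride 6) and 1,1-dimethoxyethene 7. Enone 5 comes from toluene cis-dihydrodiol 1 by diimide reduction (2), selective 4-methoxybenzylation of the distal hydroxyl (3), silylation (4) and allylic oxidation. The diol supplies C8 and C9 in the required absolute configuration.

## Roads not taken

**Alternative 1:** The cut is C9–C10. In the forward sense SmI2 would join an aldehyde carbon (C9) to a methyl ketone carbon (C10), close the ten-membered ring and create both carbinol centres as the cis-diol A1.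
- Merits: the lactone and the cis alkene are made before the ring, two stereocentres and the ring arise together, and O9 (secondary, free) is told apart from O10 (tertiary) and O8 (ether) without extra steps. In this last respect it is better than the chosen plan, which needs the silylene device to reach the same differentiation.
- Weak points: both carbonyl partners carry an α-oxygen (O8 next to C9, O1 next to C10), and ketyl radicals expel such groups. The closure is entropically costly with only one cis alkene as a turn. The diol configuration relative to C8 rests on chelation models. The open chain with five stereocentres must be built linearly.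
- Comparison: the chosen plan sets against this a ring made by strain release and a C10 centre fixed by a ring, not by a model.

**Alternative 2:** The cut is the C4–C9 bond of a cis-fused decalin. KOtBu would form the C9 alkoxide, which fragments with loss of a C5 mesylate to give the C9 ketone and the cis C4=C5 alkene of A2.
- Merits: the alkene geometry follows stereospecifically from an antiperiplanar fragmentation, at least as securely as in the chosen plan. Decalin chemistry is predictable, and there is neither light nor heat.
- Weak points: A2 has the ketone at C9 and a protected C1/C10 diol, the reverse of the target, so C9 must be reduced on the flexible ring and C1 oxidised later. The decalin needs eight stereocentres including two fully substituted carbons. The new ketone is flanked by an α-alkoxy group and sits β to the lactone oxygen, inviting elimination under the basic conditions.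
- Comparison: the chosen plan is shorter and needs no oxidation-state exchange, at the price of a thermal step.

**Alternative 3:** The cut forms C8–C9 and breaks C1–C6. A potassium alkoxide (KH, 18-crown-6) would undergo an anionic oxy-Cope rearrangement through a chair to the ten-membered dienone A3.
- Merits: the step is mild, its chair transition state is well understood, and it sets C8, C9 and the ring-trans C1=C10 alkene together. In mildness and predictability of the ring-forming event it is better than the chosen plan.
- Weak points: A3 has silicon on C8 (a Tamao–Fleming oxidation beside two alkenes and a 4-methoxybenzyl ether), no oxygen at C1 or C10 (a regio- and face-selective oxidation of C1=C10 without a lock), and no side chain at C7. It also needs a geometrically pure enol ether.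
- Comparison: the chosen plan answers with O1 built in as the enol ether, C8 and C9 from the chiral pool, and fewer late corrections.

Key step: step 15

## Route

Assumptions:
- Compounds 1, 6, 7, 14 (monomer freshly distilled) and 31 are taken as commercial.
- The C1=C10 bond of 22 is called ring-trans (C2 and C9 opposed); by the sequence rule it is Z because O1 outranks C2.

Step 1
Reactants: 1 (1S,2R)-3-methylcyclohexa-3,5-diene-1,2-diol
Product: 2 (1S,2R)-3-methylcyclohex-3-ene-1,2-diol
Conditions: KO2CN=NCO2K, AcOH, MeOH, 0 °C to rt
Reagents that add atoms: none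
Why: Diimide generated in the flask transfers two hydrogens to the less substituted, less hindered ring alkene and leaves the methyl-bearing one, the known selective reduction of arene cis-dihydrodiols; the two carbinol centres are untouched.

Step 2
Reactants: 2 (1S,2R)-3-methylcyclohex-3-ene-1,2-diol
Product: 3 (1R,6S)-6-(4-methoxybenzyloxy)-2-methylcyclohex-2-en-1-ol
Conditions: Bu2SnO, toluene, reflux (Dean–Stark); then 4-MeOC6H4CH2Cl, CsF, DMF, rt
Reagents that add atoms: 4-methoxybenzyl chloride (COc1ccc(CCl)cc1)
Why: Stannylene-acetal alkylation goes to the equatorial, less hindered oxygen distal to the methyl group (the future O8); the allylic hydroxyl, pseudoaxial to avoid A(1,2) strain with the methyl, stays free.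

Step 3
Reactants: 3 (1R,6S)-6-(4-methoxybenzyloxy)-2-methylcyclohex-2-en-1-ol
Product: 4 triethylsilyl ether of 3 at the allylic oxygen (future O9)
Conditions: Et3SiCl, imidazole, DMF, 0 °C to rt
Reagents that add atoms: chlorotriethylsilane (CC[Si](Cl)(CC)CC)
Why: Standard silylation; the allylic oxygen must be masked or the next oxidant would turn it into the wrong enone.

Step 4
Reactants: 4 triethylsilyl ether of 3
Product: 5 (4R,5S)-5-(4-methoxybenzyloxy)-3-methyl-4-(triethylsilyloxy)cyclohex-2-en-1-one
Conditions: CrO3, 3,5-dimethylpyrazole, CH2Cl2, −20 °C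
Reagents that add atoms: chromium trioxide (O=[Cr](=O)=O)
Why: Allylic oxidation by the CrO3–dimethylpyrazole complex takes the only unhindered allylic methylene to the enone; the oxygenated allylic methine and the methyl group react more slowly.

Step 5
Reactants: 6 propanoyl chloride; 7 1,1-dimethoxyethene
Product: 9 3,3-dimethoxy-2-methylcyclobutan-1-one (racemic), via methylketene 8 (not isolated)
Conditions: Et3N, Et2O, 0 °C to rt, slow addition of 6 to 7 (2 equiv)
Reagents that add atoms: none
Why: Dehydrochlorination gives methylketene, which undergoes the thermal ketene–ketene acetal [2+2] cycloaddition with its carbonyl carbon joining the nucleophilic CH2 terminus, placing the ketal next to the methyl-bearing carbon.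

Step 6
Reactants: 9 3,3-dimethoxy-2-methylcyclobutan-1-one
Product: 10 3,3-dimethoxy-2-methyl-1-(trimethylsilyloxy)cyclobut-1-ene
Conditions: Me3SiCl, NaI, Et3N, MeCN, 0 °C to rt; pentane extraction, distillation
Reagents that add atoms: chlorotrimethylsilane (C[Si](C)(C)Cl)
Why: Enol silylation under equilibrating conditions should favour the tetrasubstituted enol ether toward the methyl-bearing carbon; excess amine keeps the medium basic so that the allylic ketal does not ionise.

Step 7
Reactants: 5 (4R,5S)-5-(4-methoxybenzyloxy)-3-methyl-4-(triethylsilyloxy)cyclohex-2-en-1-one; 10 3,3-dimethoxy-2-methyl-1-(trimethylsilyloxy)cyclobut-1-ene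
Product: 11 cis-anti-cis head-to-tail photoadduct: 6-oxo tricycle with new bonds C1–C10 and C4–C5 on the face opposite O8 and O9, bearing 1-OSiMe3, 3,3-(OMe)2, 4-Me, 10-Me, 8-OPMB, 9-OSiEt3
Conditions: hν (366 nm, uranium-glass filter), 10 (5 equiv), CH2Cl2, −40 °C; then basic Al2O3
Reagents that add atoms: none
Why: Enone–alkene [2+2] photocycloaddition through the enone triplet, with the oxygen-bearing alkene carbon joining the β-carbon C10 (head to tail), on the face away from the pseudoaxial O9 and O8, and with the cyclobutane of the partner turned away from the six-membered ring; alumina converts any trans-fused adduct to the cis-fused ketone. The new centres C1, C4, C5 and C10 vanish in step 15 but decide whether step 9 can occur.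

Step 8
Reactants: 11 cis-anti-cis photoadduct
Product: 12 the C1,C9-diol of 11 (tertiary cyclobutanol at C1, secondary alcohol at C9)
Conditions: HF·pyridine, pyridine, THF, 0 °C to rt
Reagents that add atoms: none
Why: Buffered fluoride removes both silyl ethers and spares the ketal, the benzyl ether and the ketone; the cyclobutanol is safe from retro-aldol opening because its oxygen is γ to the C6 ketone and C3 is still a ketal.

Step 9
Reactants: 12 C1,C9-diol
Product: 13 9,1-O-di-tert-butylsilylene derivative of 12 (six-membered ring C9–O–Si–O–C1–C10)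
Conditions: tBu2Si(OTf)2, 2,6-lutidine, CH2Cl2, 0 °C to rt
Reagents that add atoms: di-tert-butylsilyl bis(trifluoromethanesulfonate) (CC(C)(C)[Si](OS(=O)(=O)C(F)(F)F)(OS(=O)(=O)C(F)(F)F)C(C)(C)C)
Why: Silylene protection of a 1,3-diol; the ring forms trans-fused (diequatorial) on the cyclohexanone and cis on the cyclobutane, which only the cis-anti-cis head-to-tail adduct allows, so the step also filters isomers and locks the cyclohexanone chair.

Step 10
Reactants: 13 silylene tricycle; 14 methyl glyoxylate
Product: 17 C7-[(E)-methoxycarbonylmethylidene] derivative of 13, via aldol adduct 15 (not isolated), via mesylate 16 (not isolated)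
Conditions: LiN(iPr)2, THF, −78 °C; 14; then MeSO2Cl, −78 to 0 °C; then DBU, 0 °C to rt
Reagents that add atoms: none
Why: Kinetic deprotonation at the C7 methylene (C5 is a hindered ring-fusion methine) and aldol addition at −78 °C, where the β-benzyloxy group is not expelled; mesylation and E1cB elimination give the conjugated alkylidene, which cannot aromatise in this tricycle.

Step 11
Reactants: 17 alkylidene keto ester
Product: 18 keto ester with C7 β-CH2CO2Me (equatorial, cis to O8)
Conditions: H2 (1 atm), Pd/C, pyridine (0.5 equiv), EtOAc, rt; then Et3N (cat.), MeOH, rt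
Reagents that add atoms: none
Why: Hydrogenation of the doubly activated alkene on pyridine-moderated Pd/C spares the benzyl-type ether. C7, α to the ketone, then settles by equilibration in the equatorial β position, because the axial α position is syn-axial to the cyclobutane carbon C4 in the chair fixed by the silylene.

Step 12
Reactants: 18 keto ester
Product: 19 C3 ketone (cyclobutanone) of 18
Conditions: 1 M HCl, THF, rt
Reagents that add atoms: water (O)
Why: Acid hydrolysis of the dimethyl ketal; the silylene, ester and benzyl ether tolerate dilute acid. With O1 capped, the β-oxygenated cyclobutanone cannot open by retro-aldol cleavage, and the acid completes the C7 equilibration.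

Step 13
Reactants: 19 cyclobutanone
Product: 20 (3S)-cyclobutanol: C3 hydroxyl endo (syn to C5 and C10, anti to the C4 methyl and O1)
Conditions: NaBH4 (1 equiv), MeOH–CH2Cl2, −78 °C
Reagents that add atoms: none
Why: The strained, exposed cyclobutanone is reduced before the cyclohexanone, whose faces are screened by the syn-axial C10 methyl and O8 ether and by axial C4. Hydride enters from the convex face of the bicyclo[2.2.0]hexanone, which gives the endo alcohol of S configuration.

Step 14
Reactants: 20 (3S)-cyclobutanol
Product: 21 tert-butyldimethylsilyl ether of 20 (thermolysis substrate)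
Conditions: tBuMe2SiOTf, 2,6-lutidine, CH2Cl2, −78 °C
Reagents that add atoms: tert-butyldimethylsilyl trifluoromethanesulfonate (CC(C)(C)[Si](C)(C)OS(=O)(=O)C(F)(F)F)
Why: Silylation of a hindered secondary alcohol with the triflate and a weak base; at −78 °C with lutidine the ketone is not enolised.

Step 15
Reactants: 21 silylated tricycle
Product: 22 ten-membered 4Z-enone: C6 ketone, ring-cis C4=C5, ring-trans C1=C10 enol ether inside the six-membered silylene ring (O1–Si–O9), 3β-OSitBuMe2, 8β-OPMB, 7β-CH2CO2Me
Conditions: toluene (0.01 M, 1% Et3N), stainless-steel flow coil, 220 °C, residence about 1 min, then rapid cooling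
Reagents that add atoms: none
Why: The central C1–C4 bond of the bicyclo[2.2.0]hexane breaks first, giving a cyclohexane-1,4-diyl that is tertiary at C4 and oxygen-stabilised at C1. The diyl then cleaves C5–C10, which creates the conjugated enone and the enol ether; cleaving C2–C3 instead would give a divinylcyclohexane. The closest known reaction type is the thermal cycloreversion of enone–cyclobutene photoadducts to cyclodeca-1,5-dienes. No ring closes: the cyclohexanone is enlarged by four carbons, driven by the strain of two cyclobutanes. No stereocentre is made; C1, C4, C5 and C10 become trigonal while C3, C7, C8 and C9 are carried through. The step needs C4=C5 cis: the silylene ring forces O1 cis to C9, so C1=C10 must be ring-trans, and the one-cis-one-trans course of the chair diyl then puts the cis geometry on the enone. It also needs to stop at the diene; the short, buffered residence time is meant to outrun the slower, more ordered Cope rearrangement, and the neutral medium spares the epimerisable C7.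

Step 16
Reactants: 22 ten-membered enone ester
Product: 24 trans-fused 6α,12-lactone, via hydroxy ester 23 (not isolated)
Conditions: NaBH4, CeCl3·7H2O, MeOH–THF, −78 °C; then DBU (cat.), toluene, rt
Reagents that add atoms: none
Why: Luche 1,2-reduction of the enone; hydride is expected on the outer face of the carbonyl, which also carries the C7 side chain while C8 and the transannular enol ether screen the inner face. That places H6 syn to C11 and O6 anti (6R), and the alcohol then closes on the ester to the trans lactone.

Step 17
Reactants: 24 trans lactone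
Product: 27 α-methylene lactone, via Mannich base 25 (not isolated), via ammonium iodide 26 (not isolated)
Conditions: LiN(iPr)2, THF, −78 °C; CH2=NMe2+ I−; then MeI, MeOH, rt; then NaHCO3 (aq), EtOAc
Reagents that add atoms: dimethylmethyleneammonium iodide (C=[N+](C)C.[I-])
Why: Eschenmoser methylenation (enolate aminomethylation, quaternisation, elimination); the lactone α-hydrogens are the only acidic ones because C1 is still an enol ether.

Step 18
Reactants: 27 α-methylene lactone
Product: 29 C1 ketone with 9,10-O-di-tert-butylsilylene (10S), via siloxy epoxide 28 (not isolated)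
Conditions: mCPBA, NaHCO3, CH2Cl2, −20 to 0 °C
Reagents that add atoms: 3-chloroperoxybenzoic acid (OOC(=O)c1cccc(Cl)c1)
Why: Rubottom oxidation of the only electron-rich alkene. The silylene ring holds O9 in the plane of the ring-trans enol ether, so C8 and the rest of the carbocycle cover one face and the peracid must attack the face of H9, which gives O10 cis to O9 (10S) whatever the ring conformation. The 1,4-silyl shift from O1 to O10 releases the ketone and leaves O9 and O10 protected together.

Step 19
Reactants: 29 silylene ketone
Product: 30 C8 alcohol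
Conditions: DDQ, CH2Cl2–pH 7 buffer, 0 °C
Reagents that add atoms: none
Why: Oxidative cleavage of the 4-methoxybenzyl ether, orthogonal to both silicon groups, the lactone and the alkenes; O8 is now the only free hydroxyl.

Step 20
Reactants: 30 C8 alcohol; 31 tigloyl chloride
Product: 32 C8 tiglate
Conditions: DMAP, Et3N, CH2Cl2, 0 °C to rt
Reagents that add atoms: none
Why: DMAP-catalysed acylation of the single free secondary alcohol; O9 and O10 are tied in the silylene, so neither over-acylation nor acyl migration can occur.

Step 21
Reactants: 32 C8 tiglate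
Product: 33 CNP0106709.2, (3S,6R,7S,8S,9S,10S)-3β,9β,10β-trihydroxy-1-oxo-8β-tigloyloxygermacra-4Z,11(13)-dien-6α,12-olide
Conditions: HF·pyridine, pyridine, THF, 0 °C to rt
Reagents that add atoms: none
Why: Buffered fluoride cleaves the strained five-membered silylene and the allylic silyl ether; the weakly acidic, non-nucleophilic medium leaves the methylene lactone, the tiglate and the β-hydroxy ketone intact.

## Compound list

1 | (1S,2R)-3-methylcyclohexa-3,5-diene-1,2-diol | CC1=CC=C[C@H](O)[C@@H]1O | starting material
2 | (1S,2R)-3-methylcyclohex-3-ene-1,2-diol | CC1=CCC[C@H](O)[C@@H]1O | intermediate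
3 | (1R,6S)-6-(4-methoxybenzyloxy)-2-methylcyclohex-2-en-1-ol | CC1=CCC[C@H](OCc2ccc(OC)cc2)[C@@H]1O | intermediate
4 | triethylsilyl ether of 3 | CC1=CCC[C@H](OCc2ccc(OC)cc2)[C@@H]1O[Si](CC)(CC)CC | intermediate
5 | (4R,5S)-5-(4-methoxybenzyloxy)-3-methyl-4-(triethylsilyloxy)cyclohex-2-en-1-one | CC1=CC(=O)C[C@H](OCc2ccc(OC)cc2)[C@@H]1O[Si](CC)(CC)CC | intermediate
6 | propanoyl chloride | CCC(=O)Cl | starting material
7 | 1,1-dimethoxyethene | C=C(OC)OC | starting material
8 | methylketene | CC=C=O | intermediate (not isolated)
9 | 3,3-dimethoxy-2-methylcyclobutan-1-one (racemic) | CC1C(=O)CC1(OC)OC | intermediate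
10 | 3,3-dimethoxy-2-methyl-1-(trimethylsilyloxy)cyclobut-1-ene | CC1=C(O[Si](C)(C)C)CC1(OC)OC | intermediate
11 | cis-anti-cis head-to-tail photoadduct (1-OSiMe3, 3,3-dimethoxy, 8-OPMB, 9-OSiEt3, 6-oxo) | O=C1[C@@H]2[C@@]3(C)C(OC)(OC)C[C@@]3(O[Si](C)(C)C)[C@]2(C)[C@@H](O[Si](CC)(CC)CC)[C@@H](OCc4ccc(OC)cc4)C1 | intermediate
12 | C1,C9-diol of the photoadduct | O=C1[C@@H]2[C@@]3(C)C(OC)(OC)C[C@@]3(O)[C@]2(C)[C@@H](O)[C@@H](OCc4ccc(OC)cc4)C1 | intermediate
13 | 9,1-O-di-tert-butylsilylene tricycle | O=C1[C@@H]2[C@@]3(C)C(OC)(OC)C[C@@]3(O5)[C@]2(C)[C@@H](O[Si]5(C(C)(C)C)C(C)(C)C)[C@@H](OCc4ccc(OC)cc4)C1 | intermediate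
14 | methyl glyoxylate | COC(=O)C=O | starting material
15 | C7 aldol adduct (diastereomer mixture at C7 and C11) | O=C1[C@@H]2[C@@]3(C)C(OC)(OC)C[C@@]3(O5)[C@]2(C)[C@@H](O[Si]5(C(C)(C)C)C(C)(C)C)[C@@H](OCc4ccc(OC)cc4)C1C(O)C(=O)OC | intermediate (not isolated)
16 | mesylate of 15 | O=C1[C@@H]2[C@@]3(C)C(OC)(OC)C[C@@]3(O5)[C@]2(C)[C@@H](O[Si]5(C(C)(C)C)C(C)(C)C)[C@@H](OCc4ccc(OC)cc4)C1C(OS(C)(=O)=O)C(=O)OC | intermediate (not isolated)
17 | C7 (E)-methoxycarbonylmethylidene ketone | O=C1[C@@H]2[C@@]3(C)C(OC)(OC)C[C@@]3(O5)[C@]2(C)[C@@H](O[Si]5(C(C)(C)C)C(C)(C)C)[C@@H](OCc4ccc(OC)cc4)/C1=C\C(=O)OC | intermediate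
18 | keto ester, C7 β-CH2CO2Me | O=C1[C@@H]2[C@@]3(C)C(OC)(OC)C[C@@]3(O5)[C@]2(C)[C@@H](O[Si]5(C(C)(C)C)C(C)(C)C)[C@@H](OCc4ccc(OC)cc4)[C@H]1CC(=O)OC | intermediate
19 | C3 cyclobutanone | O=C1[C@@H]2[C@@]3(C)C(=O)C[C@@]3(O5)[C@]2(C)[C@@H](O[Si]5(C(C)(C)C)C(C)(C)C)[C@@H](OCc4ccc(OC)cc4)[C@H]1CC(=O)OC | intermediate
20 | (3S)-cyclobutanol (endo hydroxyl) | O=C1[C@@H]2[C@@]3(C)[C@@H](O)C[C@@]3(O5)[C@]2(C)[C@@H](O[Si]5(C(C)(C)C)C(C)(C)C)[C@@H](OCc4ccc(OC)cc4)[C@H]1CC(=O)OC | intermediate
21 | 3-O-tert-butyldimethylsilyl tricycle (precursor of the key step) | O=C1[C@@H]2[C@@]3(C)[C@@H](O[Si](C)(C)C(C)(C)C)C[C@@]3(O5)[C@]2(C)[C@@H](O[Si]5(C(C)(C)C)C(C)(C)C)[C@@H](OCc4ccc(OC)cc4)[C@H]1CC(=O)OC | intermediate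
22 | ten-membered 4Z-enone with ring-trans C1=C10 cyclic silyl enol ether (product of the key step) | O=C1/C=C(/C)[C@@H](O[Si](C)(C)C(C)(C)C)C/C(O5)=C(\C)[C@@H](O[Si]5(C(C)(C)C)C(C)(C)C)[C@@H](OCc4ccc(OC)cc4)[C@H]1CC(=O)OC | intermediate
23 | 6α-hydroxy ester | O[C@@H]1/C=C(/C)[C@@H](O[Si](C)(C)C(C)(C)C)C/C(O5)=C(\C)[C@@H](O[Si]5(C(C)(C)C)C(C)(C)C)[C@@H](OCc4ccc(OC)cc4)[C@H]1CC(=O)OC | intermediate (not isolated)
24 | trans-fused 6α,12-lactone | C1C(=O)O[C@@H]2/C=C(/C)[C@@H](O[Si](C)(C)C(C)(C)C)C/C(O5)=C(\C)[C@@H](O[Si]5(C(C)(C)C)C(C)(C)C)[C@@H](OCc4ccc(OC)cc4)[C@@H]12 | intermediate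
25 | C11 dimethylaminomethyl lactone (epimer mixture at C11) | CN(C)CC1C(=O)O[C@@H]2/C=C(/C)[C@@H](O[Si](C)(C)C(C)(C)C)C/C(O5)=C(\C)[C@@H](O[Si]5(C(C)(C)C)C(C)(C)C)[C@@H](OCc4ccc(OC)cc4)[C@@H]12 | intermediate (not isolated)
26 | trimethylammonium iodide of 25 | C[N+](C)(C)CC1C(=O)O[C@@H]2/C=C(/C)[C@@H](O[Si](C)(C)C(C)(C)C)C/C(O5)=C(\C)[C@@H](O[Si]5(C(C)(C)C)C(C)(C)C)[C@@H](OCc4ccc(OC)cc4)[C@@H]12.[I-] | intermediate (not isolated)
27 | α-methylene lactone | C=C1C(=O)O[C@@H]2/C=C(/C)[C@@H](O[Si](C)(C)C(C)(C)C)C/C(O5)=C(\C)[C@@H](O[Si]5(C(C)(C)C)C(C)(C)C)[C@@H](OCc4ccc(OC)cc4)[C@@H]12 | intermediate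
28 | C1,C10 siloxy epoxide (oxygen on the face of H9) | C=C1C(=O)O[C@@H]2/C=C(/C)[C@@H](O[Si](C)(C)C(C)(C)C)C[C@]6(O5)O[C@@]6(C)[C@@H](O[Si]5(C(C)(C)C)C(C)(C)C)[C@@H](OCc4ccc(OC)cc4)[C@@H]12 | intermediate (not isolated)
29 | C1 ketone, 9,10-O-di-tert-butylsilylene, 8-OPMB | C=C1C(=O)O[C@@H]2/C=C(/C)[C@@H](O[Si](C)(C)C(C)(C)C)CC(=O)[C@@]5(C)O[Si](C(C)(C)C)(C(C)(C)C)O[C@H]5[C@@H](OCc4ccc(OC)cc4)[C@@H]12 | intermediate
30 | C8 alcohol | C=C1C(=O)O[C@@H]2/C=C(/C)[C@@H](O[Si](C)(C)C(C)(C)C)CC(=O)[C@@]5(C)O[Si](C(C)(C)C)(C(C)(C)C)O[C@H]5[C@@H](O)[C@@H]12 | intermediate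
31 | tigloyl chloride, (E)-2-methylbut-2-enoyl chloride | C/C=C(\C)C(=O)Cl | starting material
32 | C8 tiglate | C=C1C(=O)O[C@@H]2/C=C(/C)[C@@H](O[Si](C)(C)C(C)(C)C)CC(=O)[C@@]5(C)O[Si](C(C)(C)C)(C(C)(C)C)O[C@H]5[C@@H](OC(=O)/C(C)=C/C)[C@@H]12 | intermediate
33 | CNP0106709.2 | C=C1C(=O)O[C@@H]2/C=C(/C)[C@@H](O)CC(=O)[C@@](C)(O)[C@@H](O)[C@@H](OC(=O)/C(C)=C/C)[C@@H]12 | target

## Step count and weak points

Total: 21 steps. Longest linear sequence: 19 steps (steps 1–4 and 7–21, from 1). The cyclobutene 10 takes two steps (5 and 6) from 6 and 7.

**Step 15 (key step).** The opened 1,5-diene may go on to a Cope rearrangement during heating, since its C3 siloxy group would become an enol ether, or the diyl may cleave C2–C3 instead of C5–C10; both lead to a divinylcyclohexane. Fallback: open the tricycle one stage earlier, from cyclobutanone 19, where either escape would have to form a ketene and the C4 radical is stabilised by the carbonyl. This gives the ten-membered 3,6-diketone F1. Its less hindered C3 carbonyl, which carries an α-methyl alkenyl group and a methylene, is reduced under reagent control with the (R)-methyl oxazaborolidine and catecholborane to the (3S)-alcohol F2, and silylation with tBuMe2SiOTf returns to 22.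

**Step 6.** Enolisation may go toward the methylene carbon, or the allylic ketal may lose methanol to the vinylogous ester under the Lewis-acidic silylating conditions. Fallback: fix the enolate position by reduction instead of deprotonation. Starting from 7, 2-bromopropanoyl chloride and Et3N give, through bromo(methyl)ketene, 2-bromo-3,3-dimethoxy-2-methylcyclobutan-1-one F3; Zn and Me3SiCl in ether then deliver 10 regiospecifically.

**Step 16.** Facial selectivity may be poor or reversed: open-chain models (Felkin, chelation through O8) favour hydride delivery anti to the C7 side chain, which leads to the 6β-alcohol and the cis lactone. Fallback: accept that course from 22 and invert afterwards. The cis-fused 6β,12-lactone F4 is opened with LiOH to the 6β-hydroxy acid F5, and Mitsunobu lactonisation (PPh3, diisopropyl azodicarboxylate) closes the ring with inversion at the allylic C6, returning to 24.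

**Step 4.** The oxidant may attack the benzylic position of the 4-methoxybenzyl ether or the oxygenated allylic methine instead of the ring methylene. Fallback: oxidise before the ether is in place. From 1, 2,2-dimethoxypropane and TsOH give the acetonide F6; diimide gives F7; the same chromium reagent gives the acetonide enone F8; aqueous acetic acid frees the enone diol F9; stannylene alkylation gives the 5-O-(4-methoxybenzyl) hydroxy enone F10; and Et3SiCl returns to 5.

## Further compounds

F1 | step 15 | ten-membered 3,6-diketone with ring-trans C1=C10 cyclic silyl enol ether | O=C1/C=C(/C)C(=O)C/C(O5)=C(\C)[C@@H](O[Si]5(C(C)(C)C)C(C)(C)C)[C@@H](OCc4ccc(OC)cc4)[C@H]1CC(=O)OC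
F2 | step 15 | (3S)-hydroxy enone (22 without the C3 silyl group) | O=C1/C=C(/C)[C@@H](O)C/C(O5)=C(\C)[C@@H](O[Si]5(C(C)(C)C)C(C)(C)C)[C@@H](OCc4ccc(OC)cc4)[C@H]1CC(=O)OC
F3 | step 6 | 2-bromo-3,3-dimethoxy-2-methylcyclobutan-1-one (racemic) | CC1(Br)C(=O)CC1(OC)OC
F4 | step 16 | cis-fused 6β,12-lactone (C6 epimer of 24) | C1C(=O)O[C@H]2/C=C(/C)[C@@H](O[Si](C)(C)C(C)(C)C)C/C(O5)=C(\C)[C@@H](O[Si]5(C(C)(C)C)C(C)(C)C)[C@@H](OCc4ccc(OC)cc4)[C@@H]12
F5 | step 16 | 6β-hydroxy acid | OC(=O)C[C@H]1[C@@H](O)/C=C(/C)[C@@H](O[Si](C)(C)C(C)(C)C)C/C(O5)=C(\C)[C@@H](O[Si]5(C(C)(C)C)C(C)(C)C)[C@H]1OCc4ccc(OC)cc4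
F6 | step 4 | acetonide of 1 | CC1=CC=C[C@@H]2OC(C)(C)O[C@H]12
F7 | step 4 | acetonide of 2 | CC1=CCC[C@@H]2OC(C)(C)O[C@H]12
F8 | step 4 | acetonide enone, (4R,5S)-4,5-isopropylidenedioxy-3-methylcyclohex-2-en-1-one | CC1=CC(=O)C[C@@H]2OC(C)(C)O[C@H]12
F9 | step 4 | (4R,5S)-4,5-dihydroxy-3-methylcyclohex-2-en-1-one | CC1=CC(=O)C[C@H](O)[C@@H]1O
F10 | step 4 | (4R,5S)-4-hydroxy-5-(4-methoxybenzyloxy)-3-methylcyclohex-2-en-1-one | CC1=CC(=O)C[C@H](OCc2ccc(OC)cc2)[C@@H]1O
A1 | alternative 1 | ten-membered lactone with C9/C10 cis-diol from the pinacol closure | C1C(=O)O[C@@H]2/C=C(/C)[C@@H](O[Si](C)(C)C(C)(C)C)C[C@@H](O[Si](CC)(CC)CC)[C@@](C)(O)[C@@H](O)[C@@H](OCc3ccc(OC)cc3)[C@@H]12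
A2 | alternative 2 | ten-membered Z-enone lactone with C9 ketone and C1/C10 acetonide from the fragmentation | C1C(=O)O[C@@H]2/C=C(/C)[C@@H](O[Si](C)(C)C(C)(C)C)C[C@@H](OC3(C)C)[C@@](C)(O3)C(=O)[C@@H](OCOC)[C@@H]12
A3 | alternative 3 | ten-membered dienone with C8 silyl and C9 PMB ether from the oxy-Cope rearrangement | O=C1/C=C(/C)[C@@H](O[Si](C)(C)C(C)(C)C)C/C=C(\C)[C@@H](OCc2ccc(OC)cc2)[C@@H]([Si](C)(C)c3ccccc3)C1
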